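**Retrosynthetic overview**
- The target comes from its 5,7-di-O-methyl ether by a final BBr3 demethylation.
- The pyranone ring comes from acid cyclodehydration of 1-(6-hydroxy-2,4-dimethoxy-3-methylphenyl)dotriacontane-1,3-dione. Only the phenol next to the ring C–H is free, which fixes the methyl group at C6 rather than C8.
- The key C–C bond (C2–C3 of the chromone) comes from an intermolecular crossed Claisen condensation of the acetophenone enolate with methyl triacontanoate.
- The acetophenone comes from ortho-acetylation of symmetrical 3,5-dimethoxy-4-methylphenol, itself made by C–H borylation/oxidation of 2,6-dimethoxytoluene. The ester comes from 1-triacontanol by oxidation and esterification.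
- Ring order: benzene ring A is bought intact; the pyranone ring is the only ring formed (step 6).

Assumption: the target has no stereocentre and no stereogenic double bond, so it is one achiral compound and no stereocontrol is needed; the side chain is read as unbranched nonacosyl (29 carbons).

**Route**

Step 1
Reactants: 1 2,6-dimethoxytoluene (1,3-dimethoxy-2-methylbenzene)
Product: 3 3,5-dimethoxy-4-methylphenol, via aryl pinacol boronate 2 (not isolated)
Conditions: [Ir(OMe)(cod)]2 (1.5 mol %), 4,4'-di-tert-butyl-2,2'-bipyridine (3 mol %), B2pin2 (0.6 equiv), THF, 80 °C, 16 h; then Oxone (2KHSO5·KHSO4·K2SO4), acetone/H2O, rt, 10 min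
Reagents that add atoms: potassium peroxymonosulfate KHSO5 (active salt of Oxone), [K+].[O-]S(=O)(=O)OO
Why: Sterically controlled iridium-catalysed C–H borylation (Hartwig–Miyaura type) occurs only at the one C–H with no ortho substituent (para to the methyl group), and oxidation of the C–B bond then gives the phenol; no stereocentre is formed.

Step 2
Reactants: 3 3,5-dimethoxy-4-methylphenol
Product: 5 1-(6-hydroxy-2,4-dimethoxy-3-methylphenyl)ethanone, via difluoroboron chelate 4 (not isolated)
Conditions: AcOH, BF3·OEt2 (3 equiv), 90 °C, 3 h; then H2O/EtOH, 70 °C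
Reagents that add atoms: acetic acid, CC(=O)O
Why: BF3-mediated ortho Friedel–Crafts acylation (Fries-type) of the phenol gives a single regioisomer because the two free ring positions are equivalent by symmetry, and the BF2 chelate 4 is hydrolysed to the free o-hydroxy ketone.

Step 3
Reactants: 6 1-triacontanol
Product: 8 triacontanoic acid, via triacontanal 7 (not isolated)
Conditions: CrO3, H2SO4, H2O (Jones reagent, hexavalent chromium), acetone/THF 3:1, 40 °C
Reagents that add atoms: water, O
Why: Jones oxidation takes the primary alcohol through the aldehyde and its hydrate to the acid, and the warm acetone/THF mixture keeps the waxy substrate in solution.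

Step 4
Reactants: 8 triacontanoic acid
Product: 9 methyl triacontanoate
Conditions: MeOH (excess), H2SO4 (cat.), toluene, reflux
Reagents that add atoms: methanol, CO
Why: Fischer esterification of an unhindered acid is driven to completion by excess methanol.

Step 5
Reactants: 5 1-(6-hydroxy-2,4-dimethoxy-3-methylphenyl)ethanone; 9 methyl triacontanoate
Product: 10 1-(6-hydroxy-2,4-dimethoxy-3-methylphenyl)dotriacontane-1,3-dione
Conditions: NaH (4 equiv), THF, 0 °C → rt; then 9 (1.2 equiv) in warm THF, reflux, 6 h; aq. HCl work-up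
Reagents that add atoms: none
Why: In this intermolecular crossed Claisen condensation NaH forms the phenoxide and then the methyl-ketone enolate, which attacks the ester carbonyl; loss of methoxide and irreversible deprotonation of the 1,3-diketone drive the reaction, and the hindered aryl ketone does not self-condense.

Step 6
Reactants: 10 1-(6-hydroxy-2,4-dimethoxy-3-methylphenyl)dotriacontane-1,3-dione
Product: 12 5,7-dimethoxy-6-methyl-2-nonacosyl-4H-chromen-4-one, via 2-hydroxychroman-4-one hemiketal 11 (not isolated)
Conditions: p-TsOH·H2O (0.2 equiv), toluene, reflux, Dean–Stark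
Reagents that add atoms: none
Why: Acid-catalysed cyclodehydration closes the ring through the only free phenol (hemiketal 11, a transient racemic centre) and loses water to give the pyranone, so only the 6-methyl chromone can form because the other two oxygens are methyl ethers.

Step 7
Reactants: 12 5,7-dimethoxy-6-methyl-2-nonacosyl-4H-chromen-4-one
Product: 14 5,7-dihydroxy-6-methyl-2-nonacosyl-4H-chromen-4-one (target), via bis(dibromoboryl) ether 13 (not isolated)
Conditions: BBr3 (6 equiv), CH2Cl2, 0 °C → rt (40 °C if needed), 16 h; then H2O, 0 °C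
Reagents that add atoms: none
Why: BBr3 ether cleavage (complexation, then SN2 attack of bromide at methyl) removes both methyl groups, the 5-OMe helped by chelation to the C4 carbonyl; the anhydrous conditions keep the pyranone closed, so no Wessely–Moser isomerisation to the 8-methyl isomer occurs, and borate 13 is hydrolysed on quench.

**Compound list**

1 | 2,6-dimethoxytoluene (1,3-dimethoxy-2-methylbenzene) | COc1cccc(OC)c1C | starting material
2 | 2-(3,5-dimethoxy-4-methylphenyl)-4,4,5,5-tetramethyl-1,3,2-dioxaborolane | COc1cc(cc(OC)c1C)B1OC(C)(C)C(C)(C)O1 | intermediate (not isolated)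
3 | 3,5-dimethoxy-4-methylphenol | COc1cc(O)cc(OC)c1C | intermediate
4 | difluoroboron chelate of 5 (2,2-difluoro-5,7-dimethoxy-4,6-dimethyl-1,3,2-benzodioxaborinine, BF2 bridging the phenol and ketone oxygens) | CC1=[O+][B-](F)(F)Oc2cc(OC)c(C)c(OC)c12 | intermediate (not isolated)
5 | 1-(6-hydroxy-2,4-dimethoxy-3-methylphenyl)ethanone | CC(=O)c1c(O)cc(OC)c(C)c1OC | intermediate
6 | 1-triacontanol | CCCCCCCCCCCCCCCCCCCCCCCCCCCCCCO | starting material
7 | triacontanal | CCCCCCCCCCCCCCCCCCCCCCCCCCCCCC=O | intermediate (not isolated)
8 | triacontanoic acid | CCCCCCCCCCCCCCCCCCCCCCCCCCCCCC(=O)O | intermediate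
9 | methyl triacontanoate | CCCCCCCCCCCCCCCCCCCCCCCCCCCCCC(=O)OC | intermediate
10 | 1-(6-hydroxy-2,4-dimethoxy-3-methylphenyl)dotriacontane-1,3-dione | CCCCCCCCCCCCCCCCCCCCCCCCCCCCCC(=O)CC(=O)c1c(O)cc(OC)c(C)c1OC | intermediate
11 | 2-hydroxy-5,7-dimethoxy-6-methyl-2-nonacosyl-2,3-dihydro-4H-chromen-4-one (racemic at C2) | CCCCCCCCCCCCCCCCCCCCCCCCCCCCCC1(O)CC(=O)c2c(OC)c(C)c(OC)cc2O1 | intermediate (not isolated)
12 | 5,7-dimethoxy-6-methyl-2-nonacosyl-4H-chromen-4-one | CCCCCCCCCCCCCCCCCCCCCCCCCCCCCc1cc(=O)c2c(OC)c(C)c(OC)cc2o1 | intermediate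
13 | 5,7-bis(dibromoboryloxy)-6-methyl-2-nonacosyl-4H-chromen-4-one | CCCCCCCCCCCCCCCCCCCCCCCCCCCCCc1cc(=O)c2c(OB(Br)Br)c(C)c(OB(Br)Br)cc2o1 | intermediate (not isolated)
14 | 5,7-dihydroxy-6-methyl-2-nonacosyl-4H-chromen-4-one (achiral) | CCCCCCCCCCCCCCCCCCCCCCCCCCCCCc1cc(=O)c2c(O)c(C)c(O)cc2o1 | target

**Totals**

Total step count: 7.
Longest linear sequence: 5 steps (1 → 3 → 5 → 10 → 12 → 14, steps 1, 2, 5, 6, 7). The side-chain branch 6 → 8 → 9 joins at step 5 and is also 5 steps to the target.

**Steps most likely to fail, with fallbacks**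

Step 5 (Claisen condensation of a phenoxide-bearing ketone with a waxy, poorly soluble ester). The fallback sets out from 5 (with the aldehyde made from 6) and comes back to the route at 10. The same C–C bond is made by an intermolecular aldol addition instead. Ketone 5 is protected with MOMCl and NaH in DMF as 1-[2,4-dimethoxy-6-(methoxymethoxy)-3-methylphenyl]ethanone F1. Alcohol 6 is oxidised only as far as triacontanal 7 (TEMPO cat., PhI(OAc)2, CH2Cl2, 35 °C), which is isolated this time. The lithium enolate of F1 (LiN(iPr)2, THF, −78 °C) adds to 7 to give racemic 3-hydroxy-1-[2,4-dimethoxy-6-(methoxymethoxy)-3-methylphenyl]dotriacontan-1-one F2, whose stereocentre is removed in the next operation. Dess–Martin periodinane in CH2Cl2 oxidises it to 1-[2,4-dimethoxy-6-(methoxymethoxy)-3-methylphenyl]dotriacontane-1,3-dione F3. HCl in MeOH/THF at 60 °C removes the MOM group and gives 10, which goes on to 12 as in step 6.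

Step 7 (double demethylation; the 7-OMe may lag behind the chelation-assisted 5-OMe). The fallback sets out from 12 and comes back at 14, cleaving the two ethers one at a time by different mechanisms. AlCl3 in CH2Cl2/MeCN at 40 °C removes only the 5-O-methyl group through chelation to the C4 carbonyl and gives 5-hydroxy-7-methoxy-6-methyl-2-nonacosyl-4H-chromen-4-one F4. The remaining 7-methyl ether, para to the carbonyl, is then cleaved by SN2 attack of NaSEt in DMF at 120 °C, and acidification gives 14.

Step 1 (catalytic C–H borylation; catalyst sensitivity, and over-oxidation of the electron-rich phenol by Oxone). The fallback sets out from 1 and comes back at 5, bypassing 2, 3 and 4; the oxygen is introduced after the acetyl group instead of before it. Friedel–Crafts acetylation of 1 (AcCl, SnCl4, CH2Cl2, 0 °C) at the position ortho/para to the methoxy groups gives 1-(2,4-dimethoxy-3-methylphenyl)ethanone F5. Ketone-directed ortho C–H oxygenation at its only ortho C–H (Pd(OAc)2, divalent palladium, 5 mol %, K2S2O8, CF3CO2H/(CF3CO)2O, 50 °C) gives 2-acetyl-3,5-dimethoxy-4-methylphenyl trifluoroacetate F6. This ester is hydrolysed on work-up (aq. NaHCO3/MeOH) to 5.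

**Further compounds**

F1 | step 5 | 1-[2,4-dimethoxy-6-(methoxymethoxy)-3-methylphenyl]ethanone | CC(=O)c1c(OCOC)cc(OC)c(C)c1OC
F2 | step 5 | 3-hydroxy-1-[2,4-dimethoxy-6-(methoxymethoxy)-3-methylphenyl]dotriacontan-1-one (racemic) | CCCCCCCCCCCCCCCCCCCCCCCCCCCCCC(O)CC(=O)c1c(OCOC)cc(OC)c(C)c1OC
F3 | step 5 | 1-[2,4-dimethoxy-6-(methoxymethoxy)-3-methylphenyl]dotriacontane-1,3-dione | CCCCCCCCCCCCCCCCCCCCCCCCCCCCCC(=O)CC(=O)c1c(OCOC)cc(OC)c(C)c1OC
F4 | step 7 | 5-hydroxy-7-methoxy-6-methyl-2-nonacosyl-4H-chromen-4-one | CCCCCCCCCCCCCCCCCCCCCCCCCCCCCc1cc(=O)c2c(O)c(C)c(OC)cc2o1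
F5 | step 1 | 1-(2,4-dimethoxy-3-methylphenyl)ethanone | CC(=O)c1ccc(OC)c(C)c1OC
F6 | step 1 | 2-acetyl-3,5-dimethoxy-4-methylphenyl trifluoroacetate | CC(=O)c1c(OC(=O)C(F)(F)F)cc(OC)c(C)c1OC
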